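## Analysis of the target

- The target is an open-chain tridecane with one benzene ring on C1 and an acetoxy group on C2. There is no ring other than the arene.
- C2 is the only stereocentre. It is (R) (O > CH2Ar > CH2-alkyl > H) and, being isolated, needs only absolute control.
- C2 lies between two methylene groups, one benzylic and one at the head of a decyl tail. A carbonyl at C2 would offer a reducing catalyst two nearly identical flanks, which argues for taking C2 from the chiral pool.
- The arene is 1,3,5-trisubstituted: chain on ring C1, OMe on C3 and free OH on C5, all mutually meta. It is a resorcinol whose two oxygens are differentiated.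
- The sensitive groups are the secondary acetate, which must survive beside a free phenol, and the electron-rich phenol, which is easily over-oxidised.
- The difficulty is not the skeleton but the oxygen pattern. All three ring substituents are ortho/para directors placed meta to one another, so electrophilic substitution cannot install any of them, and only one of two hydroxyls may carry the acetyl group.
- The strategy rests on one feature. In the 3-alkylanisole 9, ring C5 is the only aromatic CH whose two neighbours are also CH; C2, C4 and C6 each have a substituent next door. A sterically governed C–H functionalisation can therefore single out C5, where the OH belongs.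

## Retrosynthetic reasoning

**Phenolic C5–O bond (12 to 11).** The C5–O bond is traced back to a C5–B bond in boronate 11. Oxidation of an aryl boronate places oxygen exactly where boron was, so the regiochemical problem moves to the borylation. The forward reaction must oxidise boron without hydrolysing the acetate and without attacking the electron-rich ring.

**Aryl C5–B bond (11 to 9 and 10).** The C5–B bond is cut to a C5–H bond, giving the mono-oxygenated arene 9 and the diboron reagent 10. This removes every resorcinol-differentiation problem: the ring is bought with one oxygen and the second is placed by the shape of the substrate. The forward reaction must choose C5 over C2, C4, C6 and all sp3 C–H bonds, and must leave the acetate and C2 alone.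

**Acetate C–O bond (9 to 8).** The acetyl group is removed to give alcohol 8. Acetylation is placed before the borylation on purpose: 8 has a single hydroxyl, so no phenol/alcohol selectivity arises, and a free OH would consume boron reagent in the next step.

**Aryl–C1 bond (8 to 5 and 6, via 7).** The bond between the ring and C1 is cut, giving epoxide 5 and the aryl Grignard reagent 7 made from bromide 6. Attack at the terminal epoxide carbon forms this bond without touching C2. Bringing the arene in at this late point of the chain assembly also allows another aryl nucleophile to be used if the late C–H step fails.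

**Epoxide C1–O and C3–C4 bonds (5 to 4 to 2 and 1, via 3).** Epoxide 5 comes from chlorohydrin 4 by ring closure, and 4 from opening of the chiral epoxide 2 by the decyl Grignard reagent 3 made from bromide 1. C2 is thus bought, not made. The CH2Cl carbon of 2 becomes C1 and the ring CH2 becomes C3, so the ranking at C2 is unchanged and the (R)-enantiomer of 2 leads to the (R)-target.

## Alternatives that were turned down

**Alternative 1: arene built by Michael–Dieckmann annulation.**
- Disconnection: the benzene ring itself is taken apart into a chiral enone and a malonate.
- Forward key step: dimethyl malonate A3 adds to the β-carbon of (R,E)-6-(tert-butyldimethylsilyloxy)heptadec-3-en-2-one A2 under methoxide. The methyl ketone enolate then condenses onto a malonate ester, giving the cyclohexanedione ester A1 with two new ring C–C bonds.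
- For it: commodity reagents, no precious metal, and a substitution pattern fixed by construction. The mono methyl enol ether of the derived dione would aromatise directly to the methoxyphenol, so the two oxygens are differentiated for free. On these points it is stronger than the chosen route.
- Against it: A2 needs four to five steps of its own. Its γ-protons are acidic under methoxide, and the dienolate can expel the δ-silyloxy group, which would destroy the only stereocentre. After A1 come ester cleavage with decarboxylation, enol ether formation, a dehydrogenative aromatisation that is harsh for the chain, desilylation and acetylation.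
- Comparison: ten or more steps against six. The chosen route buys the ring and changes one C–H bond, and C2 never sits next to an enolisable system.

**Alternative 2: three-component conjunctive coupling.**
- Disconnection: the aryl–C1 and C2–C3 bonds are cut together.
- Forward key step: vinyllithium A7 and 4,4,5,5-tetramethyl-2-undecyl-1,3,2-dioxaborolane A6 form a vinyl boron ate complex. A chiral palladium bisphosphine catalyst, after oxidative addition to 3-(benzyloxy)-5-methoxyphenyl trifluoromethanesulfonate A5, triggers 1,2-migration of the undecyl group from boron to carbon as the aryl group adds to the terminal vinyl carbon. The product is boronate A4, (R)-2-[1-(3-benzyloxy-5-methoxyphenyl)tridecan-2-yl]-4,4,5,5-tetramethyl-1,3,2-dioxaborolane.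
- For it: two C–C bonds and the stereocentre form in one catalytic enantioselective step from three simple pieces. In convergence it is stronger than the chosen route, and its step count is similar.
- Against it: A5 carries three different oxygen substituents on one ring, so it requires the resorcinol differentiation that the target makes hard. The coupling is sensitive to halide, the electron-rich triflate adds slowly to palladium, and the enantiomeric purity of C2 depends on a catalyst for a primary-alkyl migrating group. Oxidation of the C–B bond, acetylation and debenzylation must follow.
- Comparison: the chosen route offers a stereocentre of purchased purity and needs neither a differentiated resorcinol nor a final deprotection.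

**Alternative 3: nickel-electrocatalytic doubly decarboxylative coupling.**
- Disconnection: the C3–C4 bond.
- Forward key step: the redox-active esters 1,3-dioxoisoindolin-2-yl (S)-3-acetoxy-4-[3-(benzyloxy)-5-methoxyphenyl]butanoate A9 and 1,3-dioxoisoindolin-2-yl undecanoate A10 are reduced at a cathode with a nickel bipyridine catalyst. Both decarboxylate and the two primary alkyl radicals are joined through nickel to give (R)-1-[3-(benzyloxy)-5-methoxyphenyl]tridecan-2-yl acetate A8. The descriptor of A9 is S only because the CH2CO2 group outranks CH2Ar; the spatial arrangement is that of A8.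
- For it: carboxylic acid feedstocks, mild conditions, and a tail of any length can be attached late. In modularity of the chain it is stronger than the chosen route.
- Against it: the radical or alkylnickel species from A9 carries an acetoxy group β to the reacting carbon, so β-elimination to an allylarene is a built-in side path. Two primary radicals couple statistically, so A10 must be used in excess and the chiral partner is partly lost to homocoupling. A9 itself needs the differentiated resorcinol, a chain extension, an asymmetric reduction and selective unmasking of an acid next to an acetate. Debenzylation of A8 still follows.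
- Comparison: the chosen route makes the same C3–C4 bond in its first step by a polar epoxide opening with no statistical or elimination problem, and reaches the target in six steps.

Key step: step 5

Remark on the chemistry: both enantiomers of epichlorohydrin are taken as articles of commerce of high enantiomeric purity, and the (R)-enantiomer is the one required here.

## Route

**Step 1**
Reactants: 1 1-bromodecane; 2 (R)-epichlorohydrin [(R)-2-(chloromethyl)oxirane]
Product: 4 (R)-1-chlorotridecan-2-ol, via decylmagnesium bromide 3 (not isolated)
Conditions: Mg, THF, 45 °C; then 2, CuI (5 mol%), THF, −40 → 0 °C; 1 M HCl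
Reagents that add atoms: none
Why: Copper-catalysed Grignard opening of an epoxide by SN2 attack at the unsubstituted ring carbon; the decyl group becomes C4–C13 and the former ring CH2 becomes C3. No bond to the stereocentre of 2 is touched and CH2Cl still outranks the alkyl CH2, so C2 stays (R); at low temperature the magnesium chloro-alkoxide does not close to an epoxide, which prevents a second addition.

**Step 2**
Reactants: 4 (R)-1-chlorotridecan-2-ol
Product: 5 (R)-2-undecyloxirane
Conditions: NaOH (powdered, 3 equiv), Et2O, 0 °C → rt
Reagents that add atoms: none
Why: Intramolecular Williamson etherification (3-exo-tet SN2 of the alkoxide on CH2Cl); the C2–O bond is not broken, so the configuration is retained and the (R)-epoxide should result.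

**Step 3**
Reactants: 5 (R)-2-undecyloxirane; 6 3-bromoanisole (1-bromo-3-methoxybenzene)
Product: 8 (R)-1-(3-methoxyphenyl)tridecan-2-ol, via (3-methoxyphenyl)magnesium bromide 7 (not isolated)
Conditions: Mg, THF, reflux; then 5, CuI (10 mol%), THF, −30 → 0 °C; 1 M HCl
Reagents that add atoms: none
Why: Copper-catalysed opening of a terminal epoxide by an aryl Grignard reagent at the less hindered CH2, which forms the aryl–C1 bond. C2 is not a reacting centre and CH2Ar inherits the rank of the ring CH2, so the alcohol should be (R).

**Step 4**
Reactants: 8 (R)-1-(3-methoxyphenyl)tridecan-2-ol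
Product: 9 (R)-1-(3-methoxyphenyl)tridecan-2-yl acetate
Conditions: Ac2O, pyridine, DMAP (5 mol%), CH2Cl2, rt
Reagents that add atoms: acetic anhydride, CC(=O)OC(C)=O
Why: DMAP-catalysed acylation of a secondary alcohol; 8 has a single hydroxyl, so no chemoselectivity question arises, and the stereocentre is not involved.

**Step 5**
Reactants: 9 (R)-1-(3-methoxyphenyl)tridecan-2-yl acetate; 10 bis(pinacolato)diboron (1.0 equiv)
Product: 11 (R)-1-[3-methoxy-5-(4,4,5,5-tetramethyl-1,3,2-dioxaborolan-2-yl)phenyl]tridecan-2-yl acetate
Conditions: [Ir(OMe)(cod)]2 (1.5 mol%), 4,4'-di-tert-butyl-2,2'-bipyridine (3 mol%), cyclohexane, 80 °C, N2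
Reagents that add atoms: none
Why: This is an iridium-catalysed aromatic C–H borylation, and its closest known relatives are the 5-selective borylations of 3-substituted anisoles and other 1,3-disubstituted benzenes. [Ir(OMe)(cod)]2, the bipyridine and 10 should form the 16-electron tris(boryl) complex (dtbpy)Ir(Bpin)3 of trivalent iridium, which cleaves an aryl C–H bond by boryl-assisted oxidative addition and releases the aryl boronate by C–B reductive elimination; 10 then regenerates the tris(boryl) species and leaves pinacolborane. The step closes no ring and creates no stereocentre, so the only selectivity it needs is positional. The crowded metal centre cannot reach a C–H bond with an ortho substituent: ring C2 lies between the side chain and OMe, C4 is next to the branched side chain and C6 is next to OMe, which leaves C5 as the only ring C–H with hydrogen on both sides, and the new C5–B bond forms there. The sp3 C–H bonds (benzylic CH2, OCH3, acetyl CH3) should react far more slowly with a bipyridine-ligated iridium boryl at this temperature. The acetate carbonyl cannot steer the metal to C4, because the bidentate ligand leaves one open site and the chelate would be eight-membered. C2 of the chain is untouched, since the medium is neutral and aprotic and esters are tolerated by this catalyst.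

**Step 6**
Reactants: 11 (R)-1-[3-methoxy-5-(4,4,5,5-tetramethyl-1,3,2-dioxaborolan-2-yl)phenyl]tridecan-2-yl acetate
Product: 12 (R)-1-(3-hydroxy-5-methoxyphenyl)tridecan-2-yl acetate (CNP0215596.1)
Conditions: KHSO5 (as 2KHSO5·KHSO4·K2SO4, 1.1 equiv), acetone/H2O 1:1, 0 °C → rt, 15 min; then aq. NaHSO3
Reagents that add atoms: potassium peroxymonosulfate, [K+].[O-]S(=O)(=O)OO
Why: Oxidative ipso-hydroxylation of an aryl boronate: peroxymonosulfate adds to boron, the aryl group migrates from boron to oxygen with loss of sulfate, and the aryl borate hydrolyses to the phenol at the carbon that carried boron. The medium is weakly acidic and the contact time short, so the secondary acetate should survive and C2 is not affected.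

## Compound list

1 | 1-bromodecane | CCCCCCCCCCBr | starting material
2 | (R)-epichlorohydrin [(R)-2-(chloromethyl)oxirane] | ClC[C@H]1CO1 | starting material
3 | decylmagnesium bromide | CCCCCCCCCC[Mg]Br | intermediate
4 | (R)-1-chlorotridecan-2-ol | CCCCCCCCCCC[C@H](CCl)O | intermediate
5 | (R)-2-undecyloxirane | CCCCCCCCCCC[C@@H]1CO1 | intermediate
6 | 3-bromoanisole (1-bromo-3-methoxybenzene) | COc1cccc(Br)c1 | starting material
7 | (3-methoxyphenyl)magnesium bromide | COc1cccc([Mg]Br)c1 | intermediate
8 | (R)-1-(3-methoxyphenyl)tridecan-2-ol | CCCCCCCCCCC[C@H](Cc1cccc(OC)c1)O | intermediate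
9 | (R)-1-(3-methoxyphenyl)tridecan-2-yl acetate | CCCCCCCCCCC[C@H](Cc1cccc(OC)c1)OC(C)=O | intermediate
10 | bis(pinacolato)diboron | CC1(C)OB(OC1(C)C)B1OC(C)(C)C(C)(C)O1 | starting material
11 | (R)-1-[3-methoxy-5-(4,4,5,5-tetramethyl-1,3,2-dioxaborolan-2-yl)phenyl]tridecan-2-yl acetate | CCCCCCCCCCC[C@H](Cc1cc(OC)cc(B2OC(C)(C)C(C)(C)O2)c1)OC(C)=O | intermediate
12 | (R)-1-(3-hydroxy-5-methoxyphenyl)tridecan-2-yl acetate | CCCCCCCCCCC[C@H](Cc1cc(O)cc(OC)c1)OC(C)=O | target

## Step count and least certain steps

Total: 6 steps. Longest linear sequence: 6 steps (from 1 and 2 to 12); 6 and 10 enter at steps 3 and 5.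

**Step 5 (key step).**
- Risk: loss of positional control, with some borylation next to the small OMe group at C6 or at C4, and slow C–H cleavage on an electron-rich ring that leaves conversion incomplete.
- Fallback, setting out from 5 and returning at 12: the oxygen pattern is bought instead of made. Commercial 3-bromo-5-methoxyphenol F1 is benzylated (benzyl bromide, K2CO3, DMF) to 1-(benzyloxy)-3-bromo-5-methoxybenzene F2. Its Grignard reagent [3-(benzyloxy)-5-methoxyphenyl]magnesium bromide F3 opens 5 under CuI catalysis as in step 3 to give (R)-1-[3-(benzyloxy)-5-methoxyphenyl]tridecan-2-ol F4. Acetylation gives (R)-1-[3-(benzyloxy)-5-methoxyphenyl]tridecan-2-yl acetate F5, and hydrogenolysis (H2, Pd/C, EtOAc) removes the benzyl group to give 12.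

**Step 6.**
- Risk: hydrolysis of the acetate during the C–B oxidation, or further oxidation of the electron-rich phenol once it is formed.
- Fallback, setting out from 11 and returning at 12: the acetate is deliberately given up and put back. Alkaline peroxide (NaOH, H2O2, THF/MeOH) oxidises the boronate and saponifies the ester in one operation to (R)-3-(2-hydroxytridecyl)-5-methoxyphenol F6. Exhaustive acetylation (Ac2O, pyridine, DMAP) gives (R)-1-(3-acetoxy-5-methoxyphenyl)tridecan-2-yl acetate F7. Pyrrolidine in CH2Cl2 at 0 °C should cleave only the aryl acetate, whose aryloxide is the far better leaving group, and so return 12.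

**Step 3.**
- Risk: opening of the epoxide by bromide to a halohydrin, or Lewis-acid-induced rearrangement of the epoxide, because an aryl Grignard reagent is a modest nucleophile toward an unactivated alkyl oxirane.
- Fallback, setting out from 6 (as 7) and 1 (as 3) and returning at 8: the order of the two openings is reversed, so the aryl reagent meets the more reactive epoxide and the alkyl reagent the less reactive one. Reagent 7 with CuI opens (S)-epichlorohydrin F8 to (S)-1-chloro-3-(3-methoxyphenyl)propan-2-ol F9, and NaOH closes this to (S)-2-(3-methoxybenzyl)oxirane F10. Reagent 3 with CuI opens F10 at the terminal carbon to give 8. The (S)-series is needed here because CH2Cl now becomes C3.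

**Step 1.**
- Risk: erosion of enantiomeric purity by direct displacement of chloride, which after ring closure leads to the mirror-image epoxide, and double addition if the chloro-alkoxide closes too early.
- Fallback, setting out from 1 (as 3) and returning at 5: the configuration is set by resolution, independent of the purity of 2. Reagent 3 is allylated with allyl bromide to 1-tridecene F11, which is also commercial. Epoxidation with mCPBA gives rac-2-undecyloxirane F12. Hydrolytic kinetic resolution with (R,R)-(salen)Co(OAc) (salen = N,N'-bis(3,5-di-tert-butylsalicylidene)-1,2-cyclohexanediamine dianion) and 0.55 equiv of water should hydrate the (S)-epoxide to (S)-tridecane-1,2-diol F13 and leave 5.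

## Further compounds

F1 | step 5 | 3-bromo-5-methoxyphenol | COc1cc(O)cc(Br)c1
F2 | step 5 | 1-(benzyloxy)-3-bromo-5-methoxybenzene | COc1cc(Br)cc(OCc2ccccc2)c1
F3 | step 5 | [3-(benzyloxy)-5-methoxyphenyl]magnesium bromide | COc1cc([Mg]Br)cc(OCc2ccccc2)c1
F4 | step 5 | (R)-1-[3-(benzyloxy)-5-methoxyphenyl]tridecan-2-ol | CCCCCCCCCCC[C@H](Cc1cc(OCc2ccccc2)cc(OC)c1)O
F5 | step 5 | (R)-1-[3-(benzyloxy)-5-methoxyphenyl]tridecan-2-yl acetate | CCCCCCCCCCC[C@H](Cc1cc(OCc2ccccc2)cc(OC)c1)OC(C)=O
F6 | step 6 | (R)-3-(2-hydroxytridecyl)-5-methoxyphenol | CCCCCCCCCCC[C@H](Cc1cc(O)cc(OC)c1)O
F7 | step 6 | (R)-1-(3-acetoxy-5-methoxyphenyl)tridecan-2-yl acetate | CCCCCCCCCCC[C@H](Cc1cc(OC(C)=O)cc(OC)c1)OC(C)=O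
F8 | step 3 | (S)-epichlorohydrin [(S)-2-(chloromethyl)oxirane] | ClC[C@@H]1CO1
F9 | step 3 | (S)-1-chloro-3-(3-methoxyphenyl)propan-2-ol | ClC[C@@H](O)Cc1cccc(OC)c1
F10 | step 3 | (S)-2-(3-methoxybenzyl)oxirane | C1[C@@H](O1)Cc2cccc(OC)c2
F11 | step 1 | 1-tridecene | C=CCCCCCCCCCCC
F12 | step 1 | rac-2-undecyloxirane | CCCCCCCCCCCC1CO1
F13 | step 1 | (S)-tridecane-1,2-diol | CCCCCCCCCCC[C@H](O)CO
A1 | alternative 1 | methyl 2,4-dioxo-6-[(R)-2-(tert-butyldimethylsilyloxy)tridecyl]cyclohexane-1-carboxylate | CCCCCCCCCCC[C@H](CC1CC(=O)CC(=O)C1C(=O)OC)O[Si](C)(C)C(C)(C)C
A2 | alternative 1 | (R,E)-6-(tert-butyldimethylsilyloxy)heptadec-3-en-2-one | CCCCCCCCCCC[C@H](C/C=C/C(C)=O)O[Si](C)(C)C(C)(C)C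
A3 | alternative 1 | dimethyl malonate | COC(=O)CC(=O)OC
A4 | alternative 2 | (R)-2-[1-(3-benzyloxy-5-methoxyphenyl)tridecan-2-yl]-4,4,5,5-tetramethyl-1,3,2-dioxaborolane | CCCCCCCCCCC[C@H](Cc1cc(OCc2ccccc2)cc(OC)c1)B1OC(C)(C)C(C)(C)O1
A5 | alternative 2 | 3-(benzyloxy)-5-methoxyphenyl trifluoromethanesulfonate | COc1cc(OCc2ccccc2)cc(OS(=O)(=O)C(F)(F)F)c1
A6 | alternative 2 | 4,4,5,5-tetramethyl-2-undecyl-1,3,2-dioxaborolane | CCCCCCCCCCCB1OC(C)(C)C(C)(C)O1
A7 | alternative 2 | vinyllithium | [Li]C=C
A8 | alternative 3 | (R)-1-[3-(benzyloxy)-5-methoxyphenyl]tridecan-2-yl acetate | CCCCCCCCCCC[C@H](Cc1cc(OCc2ccccc2)cc(OC)c1)OC(C)=O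
A9 | alternative 3 | 1,3-dioxoisoindolin-2-yl (S)-3-acetoxy-4-[3-(benzyloxy)-5-methoxyphenyl]butanoate | O=C(C[C@H](Cc1cc(OCc2ccccc2)cc(OC)c1)OC(C)=O)ON1C(=O)c2ccccc2C1=O
A10 | alternative 3 | 1,3-dioxoisoindolin-2-yl undecanoate | CCCCCCCCCCC(=O)ON1C(=O)c2ccccc2C1=O
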